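# Synthesis plan for CNP0237201.2 (target 30): macrocyclic oxy-Cope ring contraction

Atom labels C1–C31 follow the order of the non-hydrogen atoms in the target SMILES. Locants inside systematic names are those of the name. Compound numbers 1–30 are those of the steps below.

## The problem

The target 30 is a C20 skeleton with a 3-methylbut-2-enoyl enol ester. Ring A (cyclohexane C15–C16–C17–C18–C20–C21) and ring B (cycloheptanone C5–C6–C8–C21–C20–C18–C22) share the C18–C20–C21 bridge, a bicyclo[4.3.1]decane. Ring C (tetrahydropyran C8–C10–O11–C12–C15–C21) is fused across C8–C21–C15. There are six stereocentres: quaternary C18, the tertiary carbinol C8, C21, C15, and the trans pair C5/C22 that carries the acetonyl arm and the (E)-enol ester arm. The chain C12–C17 on C18 can reach C21 only from its own face, so C18 can dictate C21 and C15, and C8 follows if its oxygen is placed anti to that attack. C5 and C22 need a separate device that relates them to C18. The (E)-enol ester is an acylating agent and loses its geometry if it is made late from an aldehyde. The C2/C6 1,4-diketone has an epimerisable C5 and can close to a cyclopentenone. The C6/C8 α-ketol does not tolerate strong base. The enabling feature is that the arms on C5 (C4, C2) and C22 (C23, C24) end in the C2 carbonyl and the C24 enol oxygen. Joining C2 to C24 turns ring B and both arms into an eleven-membered 3-hydroxy-4-acyloxy-1,5-diene, the retron of a [3,3] shift.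

## Retrosynthesis

**Rings A and C (30 → 29).** The bonds C15–C21 and O11–C12 are cut together. This leaves the cycloheptanone 29 with a C8/C21 epoxide, the C10 hydroxymethyl group and the 4-methylpent-3-enyl chain on C18. Closing the rings last means the bridged system never has to be carried, and the C8 oxygen arrives with the electrophile. The forward step is an epoxide-opening cation–olefin cyclisation ended by the C10 hydroxyl. The C6 carbonyl disfavours ionisation at C8, so opening occurs at C21.

**Epoxide (29 → 28).** The oxirane comes from the C8=C21 alkene of enone 28. This alkene is conjugated to C6, so an electrophilic metal-peroxo reagent guided by the C10 hydroxyl (for example VO(acac)2 with t-BuOOH) would find the isolated trisubstituted alkene of the side chain more nucleophilic. A nucleophilic peroxide reacts with the enone only, and is therefore preferred.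

**Ring B (28 → 26).** In the retro direction C5–C22 is cut and C2–C24 is made, which gives the eleven-membered (E,E)-dienone 26. The alternative, attaching the two arms one at a time to a finished cycloheptanone, would need a late enol ester synthesis without E/Z control. Here both arms, the trans relation and the enol ester geometry come from one thermal step. The forward reaction must use one chair. In the chair that leads to 28 the (24R)-acyloxy group and the C1 methyl on (2S)-C2 are both equatorial, so C2 is kept stereodefined although it is lost in the product.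

**Macrocycle (26 → 23).** The ring is opened at C6–C8, giving the acyclic (Z)-alkenyl iodide/enal 23 (via 25 and 24). Closure at C23–C24 would create C24, which selects the chair, in an event of unknown diastereoselectivity. Closure by olefination at C4=C5 would expose the base-labile, thermodynamically disfavoured C21=C8 enone geometry in an open chain. A Nozaki–Hiyama–Kishi closure at C6–C8 carries the alkene geometry in the iodide, and the new carbinol is erased by oxidation.

**C2/C24 and the enal (23 → 18).** The enal carbons C5–C6 come from a Wittig reaction on the α-hydroxy aldehyde 22, made by oxidation of diol ester 21. Diol ester 21 arises from the (2S,3S)-epoxy alcohol 19 and 3-methylbut-2-enoic acid 20 by opening at the allylic carbon C24 with inversion. Epoxide 19 is the Sharpless product of dienol 18. Both stereocentres are thus set by reagent control, and the ester is installed in the bond-forming step, so no selective acylation is needed.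

**Iodoalkene arm (18 → 14).** Protecting-group exchange (17, 16) and ester reduction lead back to the (Z)-α-iodoacrylate 15. Its C21=C8 bond comes from aldehyde 14 and an iodo-ylide. The kinetic (Z)-iodide is the only reliable source of the ring-cis C20/C6 relationship.

**Diene (13 → 6 + 10).** Aldehyde 14 comes from alcohol 13. The C23–C24 bond of 13 is cut to alkyne 6 and the (E)-iodide 10, which is made from prop-2-yn-1-ol 7 via 9. Hydrozirconation and Negishi coupling give the (E,E)-diene directly, with the allylic oxygen needed for the epoxidation.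

**Quaternary C18 (6 → 3 → 2 → 1).** Alkynol 6 comes from enyne 3 by hydroboration of the vinyl group and desilylation. Enyne 3 comes from geranyl phosphate 2, and so from geraniol 1, by a copper-catalysed enantioselective SN2′ alkynylation. The vinyl group becomes C20–C21 and the alkyne becomes C22–C23, so both arms of the future ring leave C18 in one step.

## Roads not taken

**Alternative 1:** The cut is C4–C5 and C22–C23 on a finished tricycle. C6 is a carbinol, C5=C22 an alkene, and the acetonyl carbons are tethered to the C6 oxygen as a mixed bromoketal.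
- Forward step: a tin radical abstracts the halogen, the C4 radical closes 5-exo onto C5, and the C22 radical is trapped by an allyl-tin reagent anti to the new ring, giving ketal A1.
- Merits: radical chemistry tolerates the neopentyl C22 next to C18. The rigid tricycle makes the trans C5/C22 outcome more predictable than a conformational choice in a macrocycle.
- Weak points: the whole tricycle with protected C8 carbinol must exist first. The allyl group has one carbon too many and must be cut back to an aldehyde, then acylated to the enol ester with no control of E/Z and under conditions that can epimerise C5 once C6 is a ketone. Ketal hydrolysis, C6 oxidation and stoichiometric tin add steps.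
- Comparison: this road is superior in the security of the C5/C22 relationship. The chosen plan offers instead an enol ester that is formed directly as the (E)-isomer and never touched again, at the price of a long approach to the macrocycle.

**Alternative 2:** The cut is C18–C20 and C16–C17. A type 2 intramolecular Diels–Alder reaction joins the exocyclic diene of a 3,4-dimethylenetetrahydropyran to a tethered (Z)-vinyl sulfone, giving the bridgehead alkene A2.
- Merits: rings A and B and quaternary C18 are made in one step around a preformed ring C. The core is reached in fewer steps than in the chosen plan.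
- Weak points: A2 has neither arm. C22 is a neopentyl methylene and C5 a plain methylene, so the vicinal trans arms and the enol ester must all be built afterwards. The bridgehead alkene must be hydrogenated from one face to set C15 and C21. The sulfone must be removed.
- Comparison: this road is better for the carbocyclic core. The chosen plan is better for the part A2 leaves open, the two arms and their geometry.

**Alternative 3:** The cut is C15–C21 in a bridged aldol reaction of a prochiral 2,2-disubstituted cycloheptane-1,3-dione. A chiral primary amine forms the enamine of one enantiotopic ketone, which adds to the pendant aldehyde and gives ketol A3.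
- Merits: C18, C21 and C15 are set catalytically from achiral material in very few steps. No other road has this economy of asymmetric induction.
- Weak points: A3 is far from the target. The C20 ketone must become a methylene, the C22 ketone a CH bearing the enol ester arm, and the C15 carbinol a C–C bond to C12. C6, C8 and C10 carry no oxygen yet. Ring C and both arms are missing.
- Comparison: the chosen plan needs a metal catalyst and a tartrate-controlled epoxidation for its stereocentres, but nearly every carbon arrives at its final oxidation level.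

Key step: step 18

Remark: in step 2 the ligand enantiomer is taken as the one that gives the (S)-configured quaternary carbon; the antipodal ligand would be used if the sense were found to be opposite.

## Route

Step 1
Reactants: 1 geraniol
Product: 2 diethyl (2E)-3,7-dimethylocta-2,6-dien-1-yl phosphate
Conditions: (EtO)2P(O)Cl, pyridine, CH2Cl2, 0 °C to rt
Reagents that add atoms: diethyl chlorophosphate, CCOP(=O)(Cl)OCC
Why: O-Phosphorylation of a primary allylic alcohol; the phosphate is the leaving group used in copper-catalysed SN2′ substitutions and the (E)-geometry of geraniol is untouched.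

Step 2
Reactants: 2 diethyl (2E)-3,7-dimethylocta-2,6-dien-1-yl phosphate
Product: 3 [(3S)-3-ethenyl-3,7-dimethyloct-6-en-1-yn-1-yl]trimethylsilane
Conditions: Me3SiC≡CH, (i-Bu)2AlH, Et3N (5 mol %), hexanes, rt; then 2, CuCl2·2H2O (5 mol %), chiral sulfonate-bearing imidazolinium salt (5 mol %), THF, −15 °C
Reagents that add atoms: ethynyltrimethylsilane, C#C[Si](C)(C)C
Why: Copper-catalysed enantioselective allylic substitution (SN2′) of an (E)-trisubstituted allylic phosphate by a dialkyl(alkynyl)aluminium, a known way to alkynyl-bearing quaternary carbons of this terpenoid type. The chiral NHC–copper complex distinguishes methyl from the 4-methylpent-3-enyl group and sets (S)-C18.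

Step 3
Reactants: 3 [(3S)-3-ethenyl-3,7-dimethyloct-6-en-1-yn-1-yl]trimethylsilane
Product: 6 (3S)-3-ethynyl-3,7-dimethyloct-6-en-1-ol, via alkylborane 4 (not isolated), via silylalkynol 5 (not isolated)
Conditions: 9-BBN, THF, 0 °C to rt; then NaOH, H2O2, H2O/MeOH, 0 °C to rt
Reagents that add atoms: hydrogen peroxide, OO
Why: Anti-Markovnikov hydroboration; 9-BBN adds to the monosubstituted vinyl group far faster than to the trisubstituted alkene or the silylalkyne. Alkaline peroxide oxidises the C–B bond, and hydroxide in methanol cleaves the C(sp)–Si bond in the same flask.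

Step 4
Reactants: 7 prop-2-yn-1-ol
Product: 9 (2E)-3-iodo-2-methylprop-2-en-1-ol, via alkenylalane 8 (not isolated)
Conditions: Me3Al, Cp2ZrCl2 (25 mol %), CH2Cl2, 0 °C to rt; then I2, THF, −30 to 0 °C
Reagents that add atoms: trimethylaluminium, C[Al](C)C; iodine, [I][I]
Why: Zirconium-catalysed syn-carboalumination (Negishi) puts methyl on the internal and aluminium on the terminal alkyne carbon; iodinolysis with retention gives the (E)-iodide.

Step 5
Reactants: 9 (2E)-3-iodo-2-methylprop-2-en-1-ol
Product: 10 triethyl{[(2E)-3-iodo-2-methylprop-2-en-1-yl]oxy}silane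
Conditions: Et3SiCl, imidazole, CH2Cl2, 0 °C
Reagents that add atoms: chlorotriethylsilane, CC[Si](CC)(CC)Cl
Why: Silylation of a primary alcohol; the triethylsilyl ether survives steps 6 to 10 and can later be removed in the presence of a tert-butyldimethylsilyl ether.

Step 6
Reactants: 6 (3S)-3-ethynyl-3,7-dimethyloct-6-en-1-ol; 10 triethyl{[(2E)-3-iodo-2-methylprop-2-en-1-yl]oxy}silane
Product: 13 (3S,4E,6E)-3,7-dimethyl-3-(4-methylpent-3-en-1-yl)-8-[(triethylsilyl)oxy]octa-4,6-dien-1-ol, via alkenylzirconocene 11 (not isolated), via alkenylzinc chloride 12 (not isolated)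
Conditions: Cp2Zr(H)Cl (2.2 equiv), THF, rt; ZnCl2, 0 °C; then 10, Pd(PPh3)4 (5 mol %), rt
Reagents that add atoms: none
Why: syn-Hydrozirconation of the terminal alkyne (zirconium at the unhindered terminus, one equivalent consumed by the hydroxyl), transmetalation to zinc and Negishi coupling at zerovalent palladium. Both partners couple with retention, so the (E,E)-diene results; the trisubstituted alkene is inert to Cp2Zr(H)Cl.

Step 7
Reactants: 13 (3S,4E,6E)-3,7-dimethyl-3-(4-methylpent-3-en-1-yl)-8-[(triethylsilyl)oxy]octa-4,6-dien-1-ol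
Product: 14 (3S,4E,6E)-3,7-dimethyl-3-(4-methylpent-3-en-1-yl)-8-[(triethylsilyl)oxy]octa-4,6-dienal
Conditions: Dess–Martin periodinane, NaHCO3, CH2Cl2, 0 °C to rt
Reagents that add atoms: none
Why: Dess–Martin oxidation of a primary alcohol under buffered conditions; the silyl ether and diene are inert and the aldehyde has no epimerisable α-centre.

Step 8
Reactants: 14 (3S,4E,6E)-3,7-dimethyl-3-(4-methylpent-3-en-1-yl)-8-[(triethylsilyl)oxy]octa-4,6-dienal
Product: 15 ethyl (2Z,5S,6E,8E)-2-iodo-5,9-dimethyl-5-(4-methylpent-3-en-1-yl)-10-[(triethylsilyl)oxy]deca-2,6,8-trienoate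
Conditions: Ph3P=CHCO2Et, N-iodosuccinimide, CH2Cl2, −20 °C; then K2CO3, 14, 0 °C to rt
Reagents that add atoms: ethyl (triphenylphosphoranylidene)acetate, CCOC(=O)C=P(c1ccccc1)(c1ccccc1)c1ccccc1; N-iodosuccinimide, O=C1CCC(=O)N1I
Why: Wittig olefination with the stabilised α-iodo ylide made in the flask. The ester ends trans to the alkyl chain, so iodine is cis to C20; this (Z)-iodide later fixes the ring-cis geometry of C21=C8.

Step 9
Reactants: 15 ethyl (2Z,5S,6E,8E)-2-iodo-5,9-dimethyl-5-(4-methylpent-3-en-1-yl)-10-[(triethylsilyl)oxy]deca-2,6,8-trienoate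
Product: 16 (2Z,5S,6E,8E)-2-iodo-5,9-dimethyl-5-(4-methylpent-3-en-1-yl)-10-[(triethylsilyl)oxy]deca-2,6,8-trien-1-ol
Conditions: (i-Bu)2AlH, CH2Cl2, −78 °C; aqueous potassium sodium tartrate
Reagents that add atoms: none
Why: 1,2-Reduction of an α,β-unsaturated ester to the allylic alcohol by diisobutylaluminium hydride; the alkenyl iodide and silyl ether are not affected at −78 °C.

Step 10
Reactants: 16 (2Z,5S,6E,8E)-2-iodo-5,9-dimethyl-5-(4-methylpent-3-en-1-yl)-10-[(triethylsilyl)oxy]deca-2,6,8-trien-1-ol
Product: 17 tert-butyl{[(2Z,5S,6E,8E)-2-iodo-5,9-dimethyl-5-(4-methylpent-3-en-1-yl)-10-[(triethylsilyl)oxy]deca-2,6,8-trien-1-yl]oxy}dimethylsilane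
Conditions: t-BuMe2SiCl, imidazole, DMF, 0 °C to rt
Reagents that add atoms: tert-butylchlorodimethylsilane, CC(C)(C)[Si](C)(C)Cl
Why: Silylation of the C10 hydroxyl, which must stay masked while the other allylic alcohol directs the epoxidation and is oxidised.

Step 11
Reactants: 17 tert-butyl{[(2Z,5S,6E,8E)-2-iodo-5,9-dimethyl-5-(4-methylpent-3-en-1-yl)-10-[(triethylsilyl)oxy]deca-2,6,8-trien-1-yl]oxy}dimethylsilane
Product: 18 (2E,4E,6S,8Z)-10-[(tert-butyldimethylsilyl)oxy]-9-iodo-2,6-dimethyl-6-(4-methylpent-3-en-1-yl)deca-2,4,8-trien-1-ol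
Conditions: PPTS (cat.), MeOH/CH2Cl2, 0 °C
Reagents that add atoms: none
Why: Acid-catalysed methanolysis removes a primary triethylsilyl ether much faster than a primary tert-butyldimethylsilyl ether, a standard selective desilylation.

Step 12
Reactants: 18 (2E,4E,6S,8Z)-10-[(tert-butyldimethylsilyl)oxy]-9-iodo-2,6-dimethyl-6-(4-methylpent-3-en-1-yl)deca-2,4,8-trien-1-ol
Product: 19 [(2S,3S)-3-{(1E,3S,5Z)-7-[(tert-butyldimethylsilyl)oxy]-6-iodo-3-methyl-3-(4-methylpent-3-en-1-yl)hepta-1,5-dien-1-yl}-2-methyloxiran-2-yl]methanol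
Conditions: Ti(OiPr)4 (10 mol %), L-(+)-diisopropyl tartrate (12 mol %), t-BuOOH (isooctane), 4 Å molecular sieves, CH2Cl2, −20 °C
Reagents that add atoms: tert-butyl hydroperoxide, CC(C)(C)OO
Why: Sharpless asymmetric epoxidation of an (E)-2-methyl allylic alcohol, the most reliable substrate class. L-(+)-Tartrate gives the (2S,3S)-oxirane (C2 and C24) by reagent control, and only the alkene of the free allylic alcohol reacts.

Step 13
Reactants: 19 [(2S,3S)-3-{(1E,3S,5Z)-7-[(tert-butyldimethylsilyl)oxy]-6-iodo-3-methyl-3-(4-methylpent-3-en-1-yl)hepta-1,5-dien-1-yl}-2-methyloxiran-2-yl]methanol; 20 3-methylbut-2-enoic acid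
Product: 21 (2S,3R,4E,6S,8Z)-10-[(tert-butyldimethylsilyl)oxy]-1,2-dihydroxy-9-iodo-2,6-dimethyl-6-(4-methylpent-3-en-1-yl)deca-4,8-dien-3-yl 3-methylbut-2-enoate
Conditions: Ti(OiPr)4 (1.5 equiv), 20 (2 equiv), CH2Cl2, 0 °C to rt
Reagents that add atoms: none
Why: Titanium-mediated opening of a 2,3-epoxy alcohol by a carboxylic acid at C3, here also the allylic carbon C24, with inversion. This gives (24R) with the ester in place and the (2S) tertiary alcohol free; SN2′ attack is blocked because C22 is neopentyl.

Step 14
Reactants: 21 (2S,3R,4E,6S,8Z)-10-[(tert-butyldimethylsilyl)oxy]-1,2-dihydroxy-9-iodo-2,6-dimethyl-6-(4-methylpent-3-en-1-yl)deca-4,8-dien-3-yl 3-methylbut-2-enoate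
Product: 23 (2E,4S,5R,6E,8S,10Z)-12-[(tert-butyldimethylsilyl)oxy]-4-hydroxy-11-iodo-4,8-dimethyl-8-(4-methylpent-3-en-1-yl)-1-oxododeca-2,6,10-trien-5-yl 3-methylbut-2-enoate, via hydroxy aldehyde 22 (not isolated)
Conditions: IBX, DMSO, rt; then Ph3P=CHCHO, rt to 40 °C
Reagents that add atoms: (triphenylphosphoranylidene)acetaldehyde, O=CC=P(c1ccccc1)(c1ccccc1)c1ccccc1
Why: IBX oxidises the primary alcohol of a 1,2-diol without glycol cleavage and leaves the tertiary alcohol. The labile α-hydroxy aldehyde is trapped in the same flask by the stabilised formyl ylide in an (E)-selective Wittig reaction.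

Step 15
Reactants: 23 (2E,4S,5R,6E,8S,10Z)-12-[(tert-butyldimethylsilyl)oxy]-4-hydroxy-11-iodo-4,8-dimethyl-8-(4-methylpent-3-en-1-yl)-1-oxododeca-2,6,10-trien-5-yl 3-methylbut-2-enoate
Product: 24 (1R,2E,4S,6Z,9E,11S)-7-{[(tert-butyldimethylsilyl)oxy]methyl}-8,11-dihydroxy-4,11-dimethyl-4-(4-methylpent-3-en-1-yl)cycloundeca-2,6,9-trien-1-yl 3-methylbut-2-enoate (both epimers at the new carbinol)
Conditions: CrCl2 (10 equiv), NiCl2 (cat.), DMSO, rt, 2 mM, slow addition
Reagents that add atoms: none
Why: Intramolecular Nozaki–Hiyama–Kishi reaction: the C–I bond adds to zerovalent nickel, the alkenyl group passes to trivalent chromium and adds 1,2 to the aldehyde, closing the eleven-membered ring at C6–C8. Aldehydes react in preference to esters, free hydroxyls are tolerated, and the alkenyl geometry is retained; the new carbinol centre is removed in step 16.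

Step 16
Reactants: 24 (1R,2E,4S,6Z,9E,11S)-7-{[(tert-butyldimethylsilyl)oxy]methyl}-8,11-dihydroxy-4,11-dimethyl-4-(4-methylpent-3-en-1-yl)cycloundeca-2,6,9-trien-1-yl 3-methylbut-2-enoate
Product: 25 (1R,2E,4S,6Z,9E,11S)-7-{[(tert-butyldimethylsilyl)oxy]methyl}-11-hydroxy-4,11-dimethyl-4-(4-methylpent-3-en-1-yl)-8-oxocycloundeca-2,6,9-trien-1-yl 3-methylbut-2-enoate
Conditions: Dess–Martin periodinane, NaHCO3, CH2Cl2, 0 °C
Reagents that add atoms: none
Why: Dess–Martin oxidation of the doubly allylic secondary alcohol; both epimers converge on the dienone and the tertiary alcohol cannot be oxidised. The low temperature keeps the [3,3] shift from starting early.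

Step 17
Reactants: 25 (1R,2E,4S,6Z,9E,11S)-7-{[(tert-butyldimethylsilyl)oxy]methyl}-11-hydroxy-4,11-dimethyl-4-(4-methylpent-3-en-1-yl)-8-oxocycloundeca-2,6,9-trien-1-yl 3-methylbut-2-enoate
Product: 26 (1R,2E,4S,6Z,9E,11S)-11-hydroxy-7-(hydroxymethyl)-4,11-dimethyl-4-(4-methylpent-3-en-1-yl)-8-oxocycloundeca-2,6,9-trien-1-yl 3-methylbut-2-enoate
Conditions: HF·pyridine, pyridine, THF, 0 °C
Reagents that add atoms: none
Why: Fluoride cleavage of the primary allylic silyl ether under buffered conditions that leave the allylic ester and the dienone intact.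

Step 18
Reactants: 26 (1R,2E,4S,6Z,9E,11S)-11-hydroxy-7-(hydroxymethyl)-4,11-dimethyl-4-(4-methylpent-3-en-1-yl)-8-oxocycloundeca-2,6,9-trien-1-yl 3-methylbut-2-enoate
Product: 28 (5S,6S,7S)-2-(hydroxymethyl)-5-methyl-5-(4-methylpent-3-en-1-yl)-6-[(E)-2-(3-methylbut-2-enoyloxy)ethenyl]-7-(2-oxopropyl)cyclohept-2-en-1-one, via enol 27 (not isolated)
Conditions: toluene (degassed), 100 °C
Reagents that add atoms: none
Why: Thermal [3,3]-sigmatropic (oxy-Cope) shift of the 3-hydroxy-4-acyloxy-1,5-diene C22=C23–C24–C2–C4=C5 inside the eleven-membered ring: C5–C22 forms as C2–C24 breaks, giving the (E)-enol ester at C23=C24 and the C2 enol 27, which tautomerises to the methyl ketone and makes the contraction irreversible. The closest known reaction type is the thermal Cope ring contraction of macrocyclic (E,E)-1,5-dienes (germacrene to elemene) combined with the oxy-Cope rearrangement; thermal Cope shifts of 3-acyloxy-1,5-dienes to enol esters are also known. Ring B closes by ring contraction, not by end-to-end cyclisation: the six reacting atoms form a chair inside the macrocycle and the tether C18–C20–C21–C8–C6 becomes the rest of the seven-membered ring. C5 and C22 are set together; both alkenes are (E), so C6 and C18 are equatorial on the chair and the two arms come out trans. Their sense relative to C18 depends on which chair is used: in the chair leading to 28 the (24R)-acyloxy group and the C1 methyl on (2S)-C2 are both equatorial, in the other both are axial, so the two pre-set centres reinforce each other and the equatorial acyloxy group becomes the (E)-enol ester. The step needs chair over boat and rearrangement without fragmentation; the strain of the (E,E,Z)-cycloundecatriene should let it run near 100 °C, below the range where retro-ene cleavage of the β-hydroxy alkene or ester pyrolysis usually start. The C21=C8 enone alkene, C18 and the side chain are spectators.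

Step 19
Reactants: 28 (5S,6S,7S)-2-(hydroxymethyl)-5-methyl-5-(4-methylpent-3-en-1-yl)-6-[(E)-2-(3-methylbut-2-enoyloxy)ethenyl]-7-(2-oxopropyl)cyclohept-2-en-1-one
Product: 29 the C8/C21 epoxide of 28, oxirane oxygen on the ring face that carries the C19 methyl and the C22 arm (anti to the 4-methylpent-3-enyl chain and the C5 acetonyl arm)
Conditions: t-BuOOH (decane), DBU, CH2Cl2, 0 °C
Reagents that add atoms: tert-butyl hydroperoxide, CC(C)(C)OO
Why: Nucleophilic (Weitz–Scheffer) epoxidation; the peroxide anion adds only to the enone, so the electron-rich side-chain alkene and the enol ester alkene are not touched. The trans arms on C5 and C22 are equatorial in the half-chair that places C18/C22 below the enone plane with the 4-methylpent-3-enyl chain pseudo-axial under C21, so the peroxide should add to the open upper face.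

Step 20
Reactants: 29 the C8/C21 epoxide of 28
Product: 30 CNP0237201.2, the tricyclic C8 carbinol (rings A, B and C) with the acetonyl arm on C5 and the (E)-enol ester arm on C22
Conditions: BF3·OEt2, CH2Cl2, −78 to −40 °C
Reagents that add atoms: none
Why: Epoxide-initiated cation–olefin cyclisation terminated by a hydroxyl: the Lewis acid polarises the C21–O bond (ionisation at C8 is disfavoured by the C6 carbonyl), C15 of the side-chain alkene attacks C21 anti to the oxygen through a chair and closes ring A (6-exo), and the C10 hydroxyl captures the tertiary C12 cation to close ring C. C21 is set by inversion, C15 by the chair with C12 equatorial, and C8 keeps its oxygen; the C8 oxygen is trans to the new C21–C15 bond and cannot compete for the cation.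

## Compound list

1 | geraniol, (2E)-3,7-dimethylocta-2,6-dien-1-ol | CC(C)=CCC/C(C)=C/CO | starting material
2 | diethyl (2E)-3,7-dimethylocta-2,6-dien-1-yl phosphate | CC(C)=CCC/C(C)=C/COP(=O)(OCC)OCC | intermediate
3 | [(3S)-3-ethenyl-3,7-dimethyloct-6-en-1-yn-1-yl]trimethylsilane | C[Si](C)(C)C#C[C@@](C)(CCC=C(C)C)C=C | intermediate
4 | 9-[(3R)-3,7-dimethyl-3-[(trimethylsilyl)ethynyl]oct-6-en-1-yl]-9-borabicyclo[3.3.1]nonane | C[Si](C)(C)C#C[C@@](C)(CCC=C(C)C)CCB1C2CCCC1CCC2 | intermediate
5 | (3S)-3,7-dimethyl-3-[(trimethylsilyl)ethynyl]oct-6-en-1-ol | C[Si](C)(C)C#C[C@@](C)(CCC=C(C)C)CCO | intermediate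
6 | (3S)-3-ethynyl-3,7-dimethyloct-6-en-1-ol | C#C[C@@](C)(CCC=C(C)C)CCO | intermediate
7 | prop-2-yn-1-ol | C#CCO | starting material
8 | dimethylaluminium (2E)-3-(dimethylalumanyl)-2-methylprop-2-en-1-olate | C[Al](C)/C=C(\C)CO[Al](C)C | intermediate
9 | (2E)-3-iodo-2-methylprop-2-en-1-ol | OC/C(C)=C/I | intermediate
10 | triethyl{[(2E)-3-iodo-2-methylprop-2-en-1-yl]oxy}silane | CC[Si](CC)(CC)OC/C(C)=C/I | intermediate
11 | (E)-alkenylzirconocene chloride from 6, hydroxyl bound as Cp2Zr(Cl) alkoxide | Cl[Zr](C1C=CC=C1)(C1C=CC=C1)/C=C/[C@@](C)(CCC=C(C)C)CCO[Zr](Cl)(C1C=CC=C1)C1C=CC=C1 | intermediate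
12 | (E)-alkenylzinc chloride from 11 | Cl[Zn]/C=C/[C@@](C)(CCC=C(C)C)CCO[Zr](Cl)(C1C=CC=C1)C1C=CC=C1 | intermediate
13 | (3S,4E,6E)-3,7-dimethyl-3-(4-methylpent-3-en-1-yl)-8-[(triethylsilyl)oxy]octa-4,6-dien-1-ol | OCC[C@](C)(CCC=C(C)C)/C=C/C=C(\C)CO[Si](CC)(CC)CC | intermediate
14 | (3S,4E,6E)-3,7-dimethyl-3-(4-methylpent-3-en-1-yl)-8-[(triethylsilyl)oxy]octa-4,6-dienal | O=CC[C@](C)(CCC=C(C)C)/C=C/C=C(\C)CO[Si](CC)(CC)CC | intermediate
15 | ethyl (2Z,5S,6E,8E)-2-iodo-5,9-dimethyl-5-(4-methylpent-3-en-1-yl)-10-[(triethylsilyl)oxy]deca-2,6,8-trienoate | CCOC(=O)/C(I)=C/C[C@](C)(CCC=C(C)C)/C=C/C=C(\C)CO[Si](CC)(CC)CC | intermediate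
16 | (2Z,5S,6E,8E)-2-iodo-5,9-dimethyl-5-(4-methylpent-3-en-1-yl)-10-[(triethylsilyl)oxy]deca-2,6,8-trien-1-ol | OC/C(I)=C/C[C@](C)(CCC=C(C)C)/C=C/C=C(\C)CO[Si](CC)(CC)CC | intermediate
17 | tert-butyl{[(2Z,5S,6E,8E)-2-iodo-5,9-dimethyl-5-(4-methylpent-3-en-1-yl)-10-[(triethylsilyl)oxy]deca-2,6,8-trien-1-yl]oxy}dimethylsilane | CC(C)(C)[Si](C)(C)OC/C(I)=C/C[C@](C)(CCC=C(C)C)/C=C/C=C(\C)CO[Si](CC)(CC)CC | intermediate
18 | (2E,4E,6S,8Z)-10-[(tert-butyldimethylsilyl)oxy]-9-iodo-2,6-dimethyl-6-(4-methylpent-3-en-1-yl)deca-2,4,8-trien-1-ol | CC(C)(C)[Si](C)(C)OC/C(I)=C/C[C@](C)(CCC=C(C)C)/C=C/C=C(\C)CO | intermediate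
19 | [(2S,3S)-3-{(1E,3S,5Z)-7-[(tert-butyldimethylsilyl)oxy]-6-iodo-3-methyl-3-(4-methylpent-3-en-1-yl)hepta-1,5-dien-1-yl}-2-methyloxiran-2-yl]methanol | CC(C)(C)[Si](C)(C)OC/C(I)=C/C[C@](C)(CCC=C(C)C)/C=C/[C@@H]1O[C@@]1(C)CO | intermediate
20 | 3-methylbut-2-enoic acid | CC(C)=CC(=O)O | starting material
21 | (2S,3R,4E,6S,8Z)-10-[(tert-butyldimethylsilyl)oxy]-1,2-dihydroxy-9-iodo-2,6-dimethyl-6-(4-methylpent-3-en-1-yl)deca-4,8-dien-3-yl 3-methylbut-2-enoate | CC(C)(C)[Si](C)(C)OC/C(I)=C/C[C@](C)(CCC=C(C)C)/C=C/[C@@H](OC(=O)C=C(C)C)[C@@](C)(O)CO | intermediate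
22 | (2R,3R,4E,6S,8Z)-10-[(tert-butyldimethylsilyl)oxy]-2-hydroxy-9-iodo-2,6-dimethyl-6-(4-methylpent-3-en-1-yl)-1-oxodeca-4,8-dien-3-yl 3-methylbut-2-enoate | CC(C)(C)[Si](C)(C)OC/C(I)=C/C[C@](C)(CCC=C(C)C)/C=C/[C@@H](OC(=O)C=C(C)C)[C@@](C)(O)C=O | intermediate
23 | (2E,4S,5R,6E,8S,10Z)-12-[(tert-butyldimethylsilyl)oxy]-4-hydroxy-11-iodo-4,8-dimethyl-8-(4-methylpent-3-en-1-yl)-1-oxododeca-2,6,10-trien-5-yl 3-methylbut-2-enoate | CC(C)(C)[Si](C)(C)OC/C(I)=C/C[C@](C)(CCC=C(C)C)/C=C/[C@@H](OC(=O)C=C(C)C)[C@@](C)(O)/C=C/C=O | intermediate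
24 | (1R,2E,4S,6Z,9E,11S)-7-{[(tert-butyldimethylsilyl)oxy]methyl}-8,11-dihydroxy-4,11-dimethyl-4-(4-methylpent-3-en-1-yl)cycloundeca-2,6,9-trien-1-yl 3-methylbut-2-enoate, both epimers at ring C8 (C6 of the target) | CC(C)=CCC[C@@]1(C)C/C=C(CO[Si](C)(C)C(C)(C)C)\C(O)/C=C/[C@](C)(O)[C@H](OC(=O)C=C(C)C)/C=C/1 | intermediate
25 | (1R,2E,4S,6Z,9E,11S)-7-{[(tert-butyldimethylsilyl)oxy]methyl}-11-hydroxy-4,11-dimethyl-4-(4-methylpent-3-en-1-yl)-8-oxocycloundeca-2,6,9-trien-1-yl 3-methylbut-2-enoate | CC(C)=CCC[C@@]1(C)C/C=C(CO[Si](C)(C)C(C)(C)C)\C(=O)/C=C/[C@](C)(O)[C@H](OC(=O)C=C(C)C)/C=C/1 | intermediate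
26 | (1R,2E,4S,6Z,9E,11S)-11-hydroxy-7-(hydroxymethyl)-4,11-dimethyl-4-(4-methylpent-3-en-1-yl)-8-oxocycloundeca-2,6,9-trien-1-yl 3-methylbut-2-enoate | CC(C)=CCC[C@@]1(C)C/C=C(CO)\C(=O)/C=C/[C@](C)(O)[C@H](OC(=O)C=C(C)C)/C=C/1 | intermediate
27 | C2 enol of 28, 7-(2-hydroxyprop-1-en-1-yl) in place of 7-(2-oxopropyl) | C/C(O)=C/[C@@H]1C(=O)C(CO)=CC[C@](C)(CCC=C(C)C)[C@H]1/C=C/OC(=O)C=C(C)C | intermediate
28 | (5S,6S,7S)-2-(hydroxymethyl)-5-methyl-5-(4-methylpent-3-en-1-yl)-6-[(E)-2-(3-methylbut-2-enoyloxy)ethenyl]-7-(2-oxopropyl)cyclohept-2-en-1-one | CC(=O)C[C@@H]1C(=O)C(CO)=CC[C@](C)(CCC=C(C)C)[C@H]1/C=C/OC(=O)C=C(C)C | intermediate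
29 | C8/C21 epoxide of 28, oxirane oxygen syn to the C19 methyl and the C22 arm, anti to the 4-methylpent-3-enyl chain and the C5 acetonyl arm | CC(=O)C[C@@H]1C(=O)[C@@]2(CO)O[C@H]2C[C@](C)(CCC=C(C)C)[C@H]1/C=C/OC(=O)C=C(C)C | intermediate
30 | CNP0237201.2: tricyclic C8 carbinol with rings A, B and C, acetonyl on C5 and (E)-2-(3-methylbut-2-enoyloxy)ethenyl on C22 | CC(=O)C[C@@H]1C(=O)[C@]2(O)COC(C)(C)[C@@H]3CC[C@@](C)(C[C@@H]32)[C@H]1/C=C/OC(=O)C=C(C)C | target

## Step count and risks

Total: 20 steps. Longest linear sequence: 18 steps (1, 2, 3, 6–20 from geraniol); steps 4 and 5 form the side branch.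

**Step 18 (key step).** The β-hydroxy alkene may fragment by a retro-ene path, or the rearrangement may pass through the other chair or a boat, which would scramble the C5/C22 relationship and the enol ester geometry. Fallback: set out from 25 and silylate the C2 hydroxyl (Me3SiOTf, 2,6-lutidine) to the bis-silyl ether F1. A silyloxy-Cope shift cannot undergo the retro-ene cleavage. Heating gives the ring-contracted enol silane F2, and HF·pyridine removes both silyl groups to rejoin the route at 28.

**Step 2.** Discrimination between methyl and the CH2 of the side chain may be incomplete, or hydroalumination of the silylalkyne may compete with alkynylaluminium formation, lowering enantiomeric purity or SN2′ selectivity. Fallback from 1: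
- Sharpless epoxidation with D-(−)-diethyl tartrate gives (2R,3R)-2,3-epoxygeraniol F3.
- Aluminium-directed alkynylation at the tertiary epoxide carbon with inversion (Et2AlC≡CSiMe3) gives diol F4.
- NaIO4 cleavage gives the α-quaternary aldehyde F5.
- Wittig methylenation (Ph3P=CH2) rejoins the route at 3.

**Step 15.** Intermolecular coupling or protodeiodination may outrun closure of the strained eleven-membered ring. Fallback from 21:
- Isolate the hydroxy aldehyde 22 after the IBX oxidation.
- Convert it by a Takai-type stannyl olefination (CrCl2, Bu3SnCHBr2, LiI) into the (E)-alkenylstannane F6.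
- Close the ring by a carbonylative Stille macrocyclisation (Pd2(dba)3, AsPh3, CO, high dilution), which gives the dienone directly and rejoins the route at 25.

**Step 19.** The peroxide anion may attack the enol ester carbonyl, the base may epimerise C5, or the peroxide may add to the lower face. Fallback from 28, which makes the C8–O bond after the rings:
- Silylate the C10 hydroxyl to the trimethylsilyl ether F7.
- Cyclise by a Me3SiOTf-catalysed conjugate cation–olefin reaction that keeps the C6 oxygen as an enol silane, giving the tricyclic enol silane F8.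
- Rubottom oxidation with dimethyldioxirane, which must come from the face opposite to ring A, followed by mild acid, rejoins the route at 30.

**Step 20.** The cation at C12 may lose a proton before the hindered C10 hydroxyl closes ring C. A 1,2-acyl shift at C21 may also compete with attack of the alkene; that case is covered by the detour given for step 19. Fallback from 29: use Me2AlCl, which favours ene-type termination, to obtain the ring A-closed isopropenyl diol F9. Then close ring C by Markovnikov hydroalkoxylation (Hg(OCOCF3)2, then NaBH4) to rejoin the route at 30. The C8 hydroxyl is trans to C15 and cannot compete.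

## Further compounds

F1 | step 18 | (1R,2E,4S,6Z,9E,11S)-7-{[(tert-butyldimethylsilyl)oxy]methyl}-4,11-dimethyl-4-(4-methylpent-3-en-1-yl)-8-oxo-11-[(trimethylsilyl)oxy]cycloundeca-2,6,9-trien-1-yl 3-methylbut-2-enoate | CC(C)=CCC[C@@]1(C)C/C=C(CO[Si](C)(C)C(C)(C)C)\C(=O)/C=C/[C@](C)(O[Si](C)(C)C)[C@H](OC(=O)C=C(C)C)/C=C/1
F2 | step 18 | ring-contracted enol silane: 28 with C10 as tert-butyldimethylsilyl ether and the acetonyl arm as its C2 trimethylsilyl enol ether | C/C(O[Si](C)(C)C)=C/[C@@H]1C(=O)C(CO[Si](C)(C)C(C)(C)C)=CC[C@](C)(CCC=C(C)C)[C@H]1/C=C/OC(=O)C=C(C)C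
F3 | step 2 | (2R,3R)-2,3-epoxygeraniol | CC(C)=CCC[C@@]1(C)O[C@@H]1CO
F4 | step 2 | (2S,3R)-3-methyl-3-(4-methylpent-3-en-1-yl)-5-(trimethylsilyl)pent-4-yne-1,2-diol | C[Si](C)(C)C#C[C@@](C)(CCC=C(C)C)[C@H](O)CO
F5 | step 2 | (2R)-2-methyl-2-(4-methylpent-3-en-1-yl)-4-(trimethylsilyl)but-3-ynal | C[Si](C)(C)C#C[C@@](C)(CCC=C(C)C)C=O
F6 | step 15 | (E)-alkenylstannane from 22: 21 with the CH2OH group replaced by (E)-CH=CH–SnBu3 | CC(C)(C)[Si](C)(C)OC/C(I)=C/C[C@](C)(CCC=C(C)C)/C=C/[C@@H](OC(=O)C=C(C)C)[C@@](C)(O)/C=C/[Sn](CCCC)(CCCC)CCCC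
F7 | step 19 | C10 trimethylsilyl ether of 28 | CC(=O)C[C@@H]1C(=O)C(CO[Si](C)(C)C)=CC[C@](C)(CCC=C(C)C)[C@H]1/C=C/OC(=O)C=C(C)C
F8 | step 19 | tricyclic C6 trimethylsilyl enol ether (C6=C8) with rings A and C closed | CC(=O)C[C@@H]1C(O[Si](C)(C)C)=C2COC(C)(C)[C@@H]3CC[C@@](C)(C[C@@H]32)[C@H]1/C=C/OC(=O)C=C(C)C
F9 | step 20 | ring A-closed diol with isopropenyl on C15, C8 hydroxyl and C10 hydroxymethyl | CC(=O)C[C@@H]1C(=O)[C@](O)(CO)[C@H]2C[C@](C)(CC[C@H]2C(C)=C)[C@H]1/C=C/OC(=O)C=C(C)C
A1 | alternative 1 | cyclic ketal spanning C2 and O7 with allyl on C22 | CO[C@]1(C)C[C@@H]2[C@H](O1)[C@]3(O[Si](CC)(CC)CC)COC(C)(C)[C@@H]4CC[C@@](C)(C[C@@H]43)[C@H]2CC=C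
A2 | alternative 2 | tricyclic bridgehead alkene with C6 ketone, C8 carbinol and sulfone on C17 | C1C(=O)[C@]2(O)COC(C)(C)C3=C2C[C@](C)([C@H](C3)S(=O)(=O)c4ccccc4)C1
A3 | alternative 3 | bicyclo[4.3.1]decane with C20 and C22 ketones and C15 carbinol | C1CC[C@@H]2[C@H](O)CC[C@@](C)(C2=O)C1=O
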